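## Retrosynthetic overview

- The target comes from its tetraacetate by lipase-catalysed global deacetylation at neutral pH, which frees four hydroxyls without touching the base-labile C2 centre.
- The C2–aryl bond and the only stereocentre come from a rhodium/chiral-diene asymmetric 1,4-addition of (3,4-diacetoxyphenyl)boronic acid to an 8-substituted 7-acetoxychromone.
- The E-hydroxyprenyl chain comes from cross-metathesis of an 8-allylchromone with methacrolein, then 1,2-reduction.
- The chromone comes from enaminone annulation of 3-allyl-2,4-dihydroxyacetophenone, made from resacetophenone by O-allylation and aromatic Claisen rearrangement.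
- Ring order: ring A is bought, ring C is closed as the chromone, ring B is attached last by the conjugate addition.

Assumption: building blocks that supply atoms of the target skeleton are numbered, protecting-group and auxiliary reagents appear on the reagent line only, and the (S,S)-diene is taken to give the 2S product by analogy with the usual facial model for rhodium/diene conjugate additions (checked by CD).

## Route

Step 1
Reactants: 1 resacetophenone (2,4-dihydroxyacetophenone); 2 allyl bromide
Product: 3 allyl ether 1-[2-hydroxy-4-(prop-2-en-1-yloxy)phenyl]ethanone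
Conditions: K2CO3 (1.1 equiv), acetone, reflux, 6 h
Reagents that add atoms: none
Why: Williamson etherification in which the 2-OH is tied up in a hydrogen bond to the acetyl group, so only the free, more acidic 4-OH is alkylated.

Step 2
Reactants: 3 allyl ether
Product: 4 C-allyl phenol 1-[2,4-dihydroxy-3-(prop-2-en-1-yl)phenyl]ethanone
Conditions: PhNEt2, 200 °C, N2, 5 h
Reagents that add atoms: none
Why: Aromatic Claisen ([3,3]-sigmatropic) rearrangement and tautomerisation, directed mainly to C3 between the two oxygens by bond fixation of the chelated ortho-hydroxy ketone, with the minor C5 isomer removed by crystallisation.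

Step 3
Reactants: 4 C-allyl phenol
Product: 5 MOM ether 1-[2-hydroxy-4-(methoxymethoxy)-3-(prop-2-en-1-yl)phenyl]ethanone
Conditions: MOMCl (1.2 equiv), iPr2NEt (1.5 equiv), CH2Cl2, 0 °C to rt
Reagents that add atoms: chloromethyl methyl ether (MOMCl), COCCl
Why: Selective O-alkylation of the non-chelated 4-OH, which prevents O-methylation of that phenol by the amide acetal in the next step.

Step 4
Reactants: 5 MOM ether; 6 N,N-dimethylformamide dimethyl acetal
Product: 9 hydroxychromone 7-hydroxy-8-(prop-2-en-1-yl)-4H-chromen-4-one, via enaminone 7 (not isolated), via MOM-protected chromone 8 (not isolated)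
Conditions: 6 (3 equiv), toluene, 100 °C, 4 h; evaporate; conc. HCl (5 equiv), MeOH, 60 °C, 3 h
Reagents that add atoms: none
Why: Enaminone condensation of the methyl ketone, then acid-promoted addition–elimination ring closure of the phenol onto the enaminone (chromone annulation) and acid methanolysis of the MOM acetal in the same pot, conditions under which a terminal allyl group is inert.

Step 5
Reactants: 9 hydroxychromone
Product: 10 chromone acetate 4-oxo-8-(prop-2-en-1-yl)-4H-chromen-7-yl acetate
Conditions: Ac2O (1.5 equiv), pyridine, CH2Cl2, 0 °C to rt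
Reagents that add atoms: acetic anhydride, CC(=O)OC(C)=O
Why: Phenol acetylation, which blocks 5-exo oxa-Michael attack of the acidic 7-OH on the enal made next and installs the ester that the enzyme removes at the end.

Step 6
Reactants: 10 chromone acetate; 11 methacrolein
Product: 12 enal 8-[(2E)-3-methyl-4-oxobut-2-en-1-yl]-4-oxo-4H-chromen-7-yl acetate
Conditions: 11 (8 equiv), second-generation Hoveyda–Grubbs catalyst [RuCl2(H2IMes)(=CH-C6H4-2-OiPr)] (5 mol%), 1,4-benzoquinone (10 mol%), CH2Cl2, 40 °C, 16 h
Reagents that add atoms: none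
Why: Olefin cross-metathesis of a terminal alkene with a slowly dimerising 1,1-disubstituted enal under thermodynamic control gives the E-trisubstituted enal (CHO trans to the benzylic CH2), with benzoquinone suppressing ruthenium-hydride isomerisation of the allyl group.

Step 7
Reactants: 12 enal
Product: 13 allylic alcohol 8-[(2E)-4-hydroxy-3-methylbut-2-en-1-yl]-4-oxo-4H-chromen-7-yl acetate
Conditions: NaBH4 (0.6 equiv), CeCl3·7H2O (1.1 equiv), MeOH/THF 3:1, −78 °C, 20 min; acetone, then aq NH4Cl
Reagents that add atoms: none
Why: Luche 1,2-reduction, in which the aldehyde is far more electrophilic at −78 °C than the vinylogous-ester chromone carbonyl, the alkene geometry is untouched, and any loss of the 7-acetate is repaired in step 8.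

Step 8
Reactants: 13 allylic alcohol
Product: 14 chromone diacetate (2E)-4-[7-(acetyloxy)-4-oxo-4H-chromen-8-yl]-2-methylbut-2-en-1-yl acetate
Conditions: Ac2O (3 equiv), pyridine, DMAP (5 mol%), CH2Cl2, 0 °C to rt
Reagents that add atoms: acetic anhydride, CC(=O)OC(C)=O
Why: DMAP-catalysed acyl transfer acetylates the primary allylic alcohol and re-acetylates any free 7-OH, so the material converges on one diacetate.

Step 9
Reactants: 15 4-bromocatechol (4-bromobenzene-1,2-diol)
Product: 16 bromo diacetate 4-bromo-1,2-phenylene diacetate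
Conditions: Ac2O (2.5 equiv), pyridine, CH2Cl2, 0 °C to rt
Reagents that add atoms: acetic anhydride, CC(=O)OC(C)=O
Why: Acetylation masks the catechol, which would otherwise chelate boron and rhodium, with esters that survive borylation and are later removed enzymatically.

Step 10
Reactants: 16 bromo diacetate
Product: 17 pinacol boronate 4-(4,4,5,5-tetramethyl-1,3,2-dioxaborolan-2-yl)-1,2-phenylene diacetate
Conditions: B2pin2 (1.2 equiv), PdCl2(dppf)·CH2Cl2 (3 mol%), KOAc (3 equiv), 1,4-dioxane, 85 °C, 12 h
Reagents that add atoms: bis(pinacolato)diboron, CC1(C)OB(OC1(C)C)B1OC(C)(C)C(C)(C)O1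
Why: Miyaura borylation (oxidative addition of the aryl bromide to zerovalent palladium, acetate-assisted transmetalation, reductive elimination) under conditions to which aryl acetates are inert.

Step 11
Reactants: 17 pinacol boronate
Product: 18 boronic acid [3,4-bis(acetyloxy)phenyl]boronic acid
Conditions: NaIO4 (3 equiv), THF/H2O 4:1, rt, 30 min; then 1 M HCl (0.5 equiv), rt, 6 h
Reagents that add atoms: water, O
Why: Hydrolysis of the boronate is driven to completion by periodate (Malaprade) cleavage of the released pinacol under mildly acidic, amine-free conditions that leave the aryl acetates intact.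

Step 12
Reactants: 14 chromone diacetate; 18 boronic acid (3 equiv)
Product: 19 flavanone tetraacetate (2E)-4-{(2S)-7-(acetyloxy)-2-[3,4-bis(acetyloxy)phenyl]-4-oxo-3,4-dihydro-2H-chromen-8-yl}-2-methylbut-2-en-1-yl acetate
Conditions: [Rh(OH)((S,S)-Ph-bod)]2 (2.5 mol%; Ph-bod = 2,5-diphenylbicyclo[2.2.2]octa-2,5-diene), toluene/H2O 10:1, 40 °C, 16 h, no added base
Reagents that add atoms: none
Why: Hayashi–Miyaura rhodium-catalysed asymmetric 1,4-addition, in which the aryl–rhodium species adds across C2=C3 on the face left open by the C2-symmetric diene to set C2 as S, run base-free so the esters survive and no retro-oxa-Michael opening occurs, with the configuration confirmed by CD (positive Cotton effect near 330 nm, negative near 290 nm).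

Step 13
Reactants: 19 flavanone tetraacetate
Product: 20 target (2S)-2-(3,4-dihydroxyphenyl)-7-hydroxy-8-[(2E)-4-hydroxy-3-methylbut-2-en-1-yl]-2,3-dihydro-4H-chromen-4-one
Conditions: lipase (triacylglycerol lipase class; immobilised Burkholderia cepacia lipase), n-BuOH (20 equiv), THF, 40 °C, N2, 24–48 h; filter off enzyme
Reagents that add atoms: none
Why: Lipase-catalysed alcoholysis (transesterification through the acyl-enzyme serine ester) removes the three aryl acetates and the primary allylic acetate at neutral pH, avoiding base that would racemise C2 through chalcone ring-opening and acid that would cyclise the 7-OH onto the side-chain alkene.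

## Compound list

1 | 2,4-dihydroxyacetophenone | CC(=O)c1ccc(O)cc1O | starting material
2 | allyl bromide | C=CCBr | starting material
3 | 1-[2-hydroxy-4-(prop-2-en-1-yloxy)phenyl]ethanone | CC(=O)c1ccc(OCC=C)cc1O | intermediate
4 | 1-[2,4-dihydroxy-3-(prop-2-en-1-yl)phenyl]ethanone | CC(=O)c1ccc(O)c(CC=C)c1O | intermediate
5 | 1-[2-hydroxy-4-(methoxymethoxy)-3-(prop-2-en-1-yl)phenyl]ethanone | CC(=O)c1ccc(OCOC)c(CC=C)c1O | intermediate
6 | N,N-dimethylformamide dimethyl acetal | COC(OC)N(C)C | starting material
7 | (2E)-3-(dimethylamino)-1-[2-hydroxy-4-(methoxymethoxy)-3-(prop-2-en-1-yl)phenyl]prop-2-en-1-one | CN(C)/C=C/C(=O)c1ccc(OCOC)c(CC=C)c1O | intermediate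
8 | 7-(methoxymethoxy)-8-(prop-2-en-1-yl)-4H-chromen-4-one | C=CCc1c(OCOC)ccc2c(=O)ccoc12 | intermediate
9 | 7-hydroxy-8-(prop-2-en-1-yl)-4H-chromen-4-one | C=CCc1c(O)ccc2c(=O)ccoc12 | intermediate
10 | 4-oxo-8-(prop-2-en-1-yl)-4H-chromen-7-yl acetate | C=CCc1c(OC(C)=O)ccc2c(=O)ccoc12 | intermediate
11 | methacrolein (2-methylprop-2-enal) | CC(=C)C=O | starting material
12 | 8-[(2E)-3-methyl-4-oxobut-2-en-1-yl]-4-oxo-4H-chromen-7-yl acetate | C/C(=C\Cc1c(OC(C)=O)ccc2c(=O)ccoc12)C=O | intermediate
13 | 8-[(2E)-4-hydroxy-3-methylbut-2-en-1-yl]-4-oxo-4H-chromen-7-yl acetate | C/C(=C\Cc1c(OC(C)=O)ccc2c(=O)ccoc12)CO | intermediate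
14 | (2E)-4-[7-(acetyloxy)-4-oxo-4H-chromen-8-yl]-2-methylbut-2-en-1-yl acetate | C/C(=C\Cc1c(OC(C)=O)ccc2c(=O)ccoc12)COC(C)=O | intermediate
15 | 4-bromobenzene-1,2-diol | Oc1ccc(Br)cc1O | starting material
16 | 4-bromo-1,2-phenylene diacetate | CC(=O)Oc1ccc(Br)cc1OC(C)=O | intermediate
17 | 4-(4,4,5,5-tetramethyl-1,3,2-dioxaborolan-2-yl)-1,2-phenylene diacetate | CC(=O)Oc1ccc(B2OC(C)(C)C(C)(C)O2)cc1OC(C)=O | intermediate
18 | [3,4-bis(acetyloxy)phenyl]boronic acid | CC(=O)Oc1ccc(B(O)O)cc1OC(C)=O | intermediate
19 | (2E)-4-{(2S)-7-(acetyloxy)-2-[3,4-bis(acetyloxy)phenyl]-4-oxo-3,4-dihydro-2H-chromen-8-yl}-2-methylbut-2-en-1-yl acetate | C/C(=C\Cc1c(OC(C)=O)ccc2c1O[C@H](c1ccc(OC(C)=O)c(OC(C)=O)c1)CC2=O)COC(C)=O | intermediate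
20 | (2S)-2-(3,4-dihydroxyphenyl)-7-hydroxy-8-[(2E)-4-hydroxy-3-methylbut-2-en-1-yl]-2,3-dihydro-4H-chromen-4-one | C/C(=C\Cc1c(O)ccc2c1O[C@H](c1ccc(O)c(O)c1)CC2=O)CO | target

## Step count and risks

Total steps: 13. Longest linear sequence: 10 steps (steps 1–8, 12, 13); the boronic acid branch is 3 steps (9–11).

**Step 12 (asymmetric 1,4-addition).** Chromones are sluggish acceptors, and 14 carries a C8 chain with an allylic acetate close to the reacting ring. The fallback sets out from 10 (with 18) and comes back at 19. The aryl group is added before the side chain exists: 10 and 18 under the same hydroxo-rhodium/(S,S)-diene catalysis give the 8-allyl (2S)-flavanone triacetate F1. Cross-metathesis of F1 with 11 (second-generation Hoveyda–Grubbs catalyst, CH2Cl2, 40 °C) gives the E-enal flavanone triacetate F2. NaBH4/CeCl3·7H2O at −78 °C reduces the aldehyde ahead of the aryl ketone and gives the allylic alcohol flavanone triacetate F3. Ac2O/pyridine then returns to 19. All steps after the stereocentre are neutral or only weakly basic with every phenol acylated, so C2 is not at risk.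

**Step 6 (cross-metathesis with methacrolein).** Methacrolein is a poor metathesis partner and allylarenes can isomerise. The fallback sets out from 10 and comes back at 13. Compound 10 is cross-metathesised with 2-methyl-2-butene used as co-solvent (second-generation Grubbs catalyst, rt), a far more dependable partner, to give the 8-prenyl chromone acetate F4. Allylic C–H hydroxylation of F4 with catalytic SeO2 and t-BuOOH (CH2Cl2, rt) oxidises the E-methyl group selectively and gives 13 directly. Any over-oxidised enal is 12 and simply passes through step 7. This is done at the chromone stage, where SeO2 cannot dehydrogenate the heterocycle.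

**Step 13 (enzymatic global deacetylation).** The 7-acetate is flanked by the C8 chain and the catechol diacetate may stall at a monoacetate. The fallback sets out from 19 and comes back at 20. The three aryl acetates are first removed chemically by NH4OAc-mediated methanolysis in aqueous MeOH at rt, which is neutral and selective for aryl esters, to give the side-chain monoacetate triphenol F5. The lipase (n-BuOH, t-BuOMe, 30 °C) then has to cleave only the unhindered primary allylic acetate, its best substrate class, giving 20 without base or acid.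

## Further compounds

F1 | step 12 | (2S)-2-[3,4-bis(acetyloxy)phenyl]-4-oxo-8-(prop-2-en-1-yl)-3,4-dihydro-2H-chromen-7-yl acetate | C=CCc1c(OC(C)=O)ccc2c1O[C@H](c1ccc(OC(C)=O)c(OC(C)=O)c1)CC2=O
F2 | step 12 | (2S)-2-[3,4-bis(acetyloxy)phenyl]-8-[(2E)-3-methyl-4-oxobut-2-en-1-yl]-4-oxo-3,4-dihydro-2H-chromen-7-yl acetate | C/C(=C\Cc1c(OC(C)=O)ccc2c1O[C@H](c1ccc(OC(C)=O)c(OC(C)=O)c1)CC2=O)C=O
F3 | step 12 | (2S)-2-[3,4-bis(acetyloxy)phenyl]-8-[(2E)-4-hydroxy-3-methylbut-2-en-1-yl]-4-oxo-3,4-dihydro-2H-chromen-7-yl acetate | C/C(=C\Cc1c(OC(C)=O)ccc2c1O[C@H](c1ccc(OC(C)=O)c(OC(C)=O)c1)CC2=O)CO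
F4 | step 6 | 8-(3-methylbut-2-en-1-yl)-4-oxo-4H-chromen-7-yl acetate | CC(C)=CCc1c(OC(C)=O)ccc2c(=O)ccoc12
F5 | step 13 | (2E)-4-[(2S)-2-(3,4-dihydroxyphenyl)-7-hydroxy-4-oxo-3,4-dihydro-2H-chromen-8-yl]-2-methylbut-2-en-1-yl acetate | C/C(=C\Cc1c(O)ccc2c1O[C@H](c1ccc(O)c(O)c1)CC2=O)COC(C)=O
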